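The earlier runs and the new flask stem from a simulated flask for an exercise, noise included.

- Early on, Thursday's flask makes product at 11.1 mM d⁻¹.
- That pace turns the 15.0 mM of reagent charged to midnight in 1.35 d. Yet at 6.00 d, Thursday's flask still holds 26.1% of its reagent unturned. These two numbers seem to clash.

| setting | Sunday's | Thursday's | Monday's | dusk | midnight | summer | spring |
|---|---|---|---|---|---|---|---|
| substrate | 7.8 mM | 28 mM | 23 mM | 6.0 mM | 23 mM | 23 mM | 23 mM |
| reagent | 34.5 mM | 34.5 mM | 34.5 mM | 15.0 mM | 15.0 mM | 25.0 mM | 34.5 mM |
| initiator | 0.57 mM | 0.57 mM | 1.3 mM | 2.5 mM | 0.57 mM | 0.57 mM | 0.57 mM |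
| remark | run made earlier | run made earlier | run made earlier |  |  |  |  |
| time |  |  |  | 12 d | 12 d | 12 d | 12 d |

- Sunday's (time / d: product / %, substrate / %): 1.67: 96, 0; 3.00: 92, 0; 5.00: 99, 2; 6.00: 97, 0; 8.00: 100, 0
- Thursday's (time / d: product / %, substrate / %): 0.833: 33, 64; 2.00: 61, 38; 4.00: 82, 16; 6.00: 91, 5; 8.00: 96, 0
- Monday's (time / d: product / %, substrate / %): 0.833: 59, 38; 2.00: 94, 2; 4.00: 96, 0; 6.00: 96, 2; 8.00: 93, 0

(standard deviation of a reading: 1.5 percentage points)

- in percentages every species weighs as the substrate in it: one ended chains B counts as two
- steps that have been proposed: initiator -> 2 initiating radical; substrate + initiating radical -> chain carrier; reagent + chain carrier -> product + initiating radical; 2 initiating radical -> ended chains A; 2 chain carrier -> ended chains B; reagent <-> dormant form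

1. the flasks by amount of product, in percent of the substrate charged, highest first, at 12 d (dusk / midnight / summer / spring)
2. the same order at 30 h (dusk / midnight / summer / spring)
3. the amount of product, in percent of the substrate charged of the flask you put first, at 12 d
4. the amount of product, in percent of the substrate charged of the flask you put last, at 12 d

- I treat the reagent loss as pseudo-first-order and define the exposure as ln([reagent] charged / [reagent] not yet turned).
- Thursday's readings give an exposure of 0.683 at 2.00 d, 1.10 at 4.00 d and 1.34 at 6.00 d.
- The gain up to 6.00 d is about 0.598 of the gain before it, as a reading. I carry that on for 3 more windows and reach 1.63 at 12 d.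
- As a mean, that is 0.136 d⁻¹. This is lower than the 0.374 d⁻¹ of the first 0.833 d. So the clash clears: the early pace is not the mean.
- By my reckoning, this leaves 19.6% of the reagent charge at 12 d. I call this the reagent survival: the share of charged reagent not turned into product, free or dormant. I assume that it holds at 0.57 mM of initiator and at 12 d in a flask that still has substrate.
- For midnight, my reckoning gives 52.4%.
- The forecast orders the flasks spring > summer > dusk > midnight at 12 d and dusk > spring > summer > midnight at 30 h. It puts the top at 95.5% (93.5% to 97.5%) and the low at 54% (49% to 60%).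
- Its ground is: “Loss of reagent is first order, nearly independent of substrate, and scales with √initiator”. Its exposure is 1.77, and its midnight is higher than mine.
- The flasks give spring > summer > dusk > midnight at 12 d and dusk > spring > summer > midnight at 30 h, with spring at 96.3% and midnight at 54.7%.

    initiator → 2 initiating radical (k = 0.0150 h⁻¹)
    substrate + initiating radical → chain carrier (k = 3.30 × 10⁵ M⁻¹ s⁻¹)
    reagent + chain carrier → product + initiating radical (k = 2.10 × 10⁷ M⁻¹ h⁻¹)
    2 initiating radical → ended chains A (k = 1.20 × 10⁹ M⁻¹ s⁻¹)
    2 chain carrier → ended chains B (k = 2.00 × 10⁹ M⁻¹ s⁻¹)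
    reagent ⇌ dormant form (K = 0.480, k = 0.0490 h⁻¹)

- The consumption of reagent is the main reason for midnight's shortfall: with reagent held, midnight gives 96.4% instead of 54.7%. Midnight's result reads back as a survival of 16.1%, against my 19.6%. Carried to a neighbour of midnight charged with 92 mM of substrate, that survival gives 13.7%, and that neighbour ends at 13.7%.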